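**Retrosynthetic overview**
1. Confluentic acid ⇒ depside aldehyde (the last step is CHO → CO2H) ⇒ cut of the aryl ester C–O bond into a ring A keto acid and a ring B phenol aldehyde.
2. Key cut in ring A is the aryl C6–CH2 bond, not the usual CH2–C(=O) bond. Cyclometallated C6 of 4-methoxysalicylic acid (aryl nucleophile) joins a hexanoyl sulfoxonium ylide used as the cation +CH2C(=O)C5H11 (enolonium equivalent, DMSO as nucleofuge).
3. Ylide ⇒ hexanoyl chloride + trimethylsulfoxonium iodide.
4. Ring B ⇒ formylation para to the free OH of 3-methoxy-5-pentylphenol ⇒ mono-demethylation of olivetol dimethyl ether.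
5. Ring order: both benzene rings are bought. The only ring made is a transient pyranone (isocoumarin), which closes after the key step and is opened again in the same pot.

Assumption: the SMILES holds no stereocentre and no stereogenic double bond, so the target is achiral and no stereocontrol is needed.

**Step 1**
Reactants: 1 trimethylsulfoxonium iodide; 2 hexanoyl chloride
Product: 4 1-[dimethyl(oxo)-λ6-sulfanylidene]heptan-2-one, via dimethylsulfoxonium methylide 3 (not isolated)
Conditions: 1 (3 equiv), KOtBu (3 equiv), THF, reflux, 2 h; then 2 (1 equiv), 0 °C to rt, 3 h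
Reagents that add atoms: none
Why: Corey–Chaykovsky methylide formation followed by C-acylation works because a second equivalent of 3 deprotonates the first-formed β-keto sulfoxonium salt to the stabilised, bench-stable ylide 4, which is inert to further acylation; no stereocentre is formed.

**Step 2 (key step)**
Reactants: 4 1-[dimethyl(oxo)-λ6-sulfanylidene]heptan-2-one; 5 2-hydroxy-4-methoxybenzoic acid (4-methoxysalicylic acid)
Product: 7 2-hydroxy-4-methoxy-6-(2-oxoheptyl)benzoic acid, via 8-hydroxy-6-methoxy-3-pentylisocoumarin 6 (not isolated)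
Conditions: 4 (1.5 equiv), [RuCl2(p-cymene)]2 (5 mol %), AgSbF6 (20 mol %), KOAc (30 mol %), ClCH2CH2Cl, 100 °C, sealed tube, 16 h; aq NaHCO3 wash, evaporate; then KOH (2 M, 5 equiv), EtOH–H2O, 60 °C; Et2O wash; then 1 M HCl, 0 °C, pH 2–3
Reagents that add atoms: potassium hydroxide (KOH), [K+].[OH-]
Why: Carboxylate-directed C–H ruthenation by divalent ruthenium (weak O-coordination, concerted metalation–deprotonation) can only occur at C6, the sole free ortho position, and the resulting aryl–ruthenium nucleophile migrates onto the ylide carbon once DMSO has left (α-oxo carbene migratory insertion, so the ketone α-carbon acts as an enolonium equivalent and two natively nucleophilic carbons are joined), which is the known C–H/O–H annulation of benzoic acids with α-carbonyl sulfoxonium ylides to 3-substituted isocoumarins, here stretched to a free salicylic acid, after which hydroxide opens the enol lactone irreversibly as the carboxylate; no stereocentre is formed.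

**Step 3**
Reactants: 8 1,3-dimethoxy-5-pentylbenzene (olivetol dimethyl ether)
Product: 9 3-methoxy-5-pentylphenol
Conditions: NaSEt (2 equiv), DMF, 140 °C, 3 h; then 1 M HCl
Reagents that add atoms: none
Why: Thiolate SN2 O-demethylation (Feutrill–Mirrington type) stops after one methyl group because the phenoxide formed makes the remaining aryl oxide far too poor a leaving group; no stereocentre is formed.

**Step 4**
Reactants: 9 3-methoxy-5-pentylphenol
Product: 11 4-hydroxy-2-methoxy-6-pentylbenzaldehyde, via aryl iminium chloride 10 (not isolated)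
Conditions: POCl3 (1.3 equiv), DMF, 0 °C to rt, 12 h; then H2O, 50 °C; extraction into aq Na2CO3, then SiO2
Reagents that add atoms: N,N-dimethylformamide, CN(C)C=O (formyl carbon); water, O (formyl oxygen)
Why: Vilsmeier–Haack formylation goes mainly para to the free hydroxyl, the strongest donor, at the carbon that is also ortho to OMe, and the minor ortho-hydroxy aldehydes are chelated, far less polar and not extracted by aqueous Na2CO3, so 11 is easily separated; no stereocentre is formed.

**Step 5**
Reactants: 7 2-hydroxy-4-methoxy-6-(2-oxoheptyl)benzoic acid; 11 4-hydroxy-2-methoxy-6-pentylbenzaldehyde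
Product: 13 4-formyl-3-methoxy-5-pentylphenyl 2-hydroxy-4-methoxy-6-(2-oxoheptyl)benzoate, via O-acylisourea 12 (not isolated)
Conditions: DCC (1.1 equiv), toluene, 0 °C to rt, 16 h, no base
Reagents that add atoms: none
Why: In this DMAP-free carbodiimide (Steglich-type) esterification the acidic para-formyl phenol 11 protonates and then captures the O-acylisourea faster than the chelated 2-OH of 7 can, and leaving out base limits the competing enol lactonisation to 6, which can be recycled with KOH; no stereocentre is formed.

**Step 6**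
Reactants: 13 4-formyl-3-methoxy-5-pentylphenyl 2-hydroxy-4-methoxy-6-(2-oxoheptyl)benzoate
Product: 14 confluentic acid, 4-{[2-hydroxy-4-methoxy-6-(2-oxoheptyl)benzoyl]oxy}-2-methoxy-6-pentylbenzoic acid
Conditions: NaClO2 (3 equiv), NaH2PO4 (4 equiv), 2-methyl-2-butene (30 equiv), t-BuOH–THF–H2O, 0 °C to rt
Reagents that add atoms: sodium chlorite (NaClO2), [Na+].[O-]Cl=O
Why: Pinnick (Lindgren–Kraus) oxidation at about pH 4 turns ArCHO into ArCO2H without touching the aryl ester, the ketone or the chelated phenol, while the large excess of alkene removes HOCl before it can chlorinate ring A; no stereocentre is formed.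

**Compound list**
1 | trimethylsulfoxonium iodide | C[S+](C)(C)=O.[I-] | starting material
2 | hexanoyl chloride | CCCCCC(=O)Cl | starting material
3 | dimethylsulfoxonium methylide | C=S(C)(C)=O | intermediate (not isolated)
4 | 1-[dimethyl(oxo)-λ6-sulfanylidene]heptan-2-one | CCCCCC(=O)C=S(C)(C)=O | intermediate
5 | 2-hydroxy-4-methoxybenzoic acid | COc1ccc(C(=O)O)c(O)c1 | starting material
6 | 8-hydroxy-6-methoxy-3-pentyl-1H-isochromen-1-one | CCCCCC1=Cc2cc(OC)cc(O)c2C(=O)O1 | intermediate (not isolated)
7 | 2-hydroxy-4-methoxy-6-(2-oxoheptyl)benzoic acid | CCCCCC(=O)Cc1cc(OC)cc(O)c1C(=O)O | intermediate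
8 | 1,3-dimethoxy-5-pentylbenzene | CCCCCc1cc(OC)cc(OC)c1 | starting material
9 | 3-methoxy-5-pentylphenol | CCCCCc1cc(O)cc(OC)c1 | intermediate
10 | (4-hydroxy-2-methoxy-6-pentylbenzylidene)dimethyliminium chloride | CCCCCc1cc(O)cc(OC)c1C=[N+](C)C.[Cl-] | intermediate (not isolated)
11 | 4-hydroxy-2-methoxy-6-pentylbenzaldehyde | CCCCCc1cc(O)cc(OC)c1C=O | intermediate
12 | O-acylisourea of 7 with DCC | CCCCCC(=O)Cc1cc(OC)cc(O)c1C(=O)OC(=NC1CCCCC1)NC1CCCCC1 | intermediate (not isolated)
13 | 4-formyl-3-methoxy-5-pentylphenyl 2-hydroxy-4-methoxy-6-(2-oxoheptyl)benzoate | CCCCCC(=O)Cc1cc(OC)cc(O)c1C(=O)Oc1cc(CCCCC)c(C=O)c(OC)c1 | intermediate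
14 | confluentic acid (achiral) | CCCCCC(=O)Cc1cc(OC)cc(O)c1C(=O)Oc1cc(CCCCC)c(C(=O)O)c(OC)c1 | target

**Count**
- Total steps: 6 (step 2 is a telescoped two-stage operation).
- Longest linear sequence: 4 (steps 1, 2, 5, 6 or steps 3, 4, 5, 6).

**Three steps most likely to fail**

Step 2. The free salicylate may chelate and deactivate ruthenium. It may also be O-alkylated by the protonated ylide, or decarboxylate at 100 °C. The fallback sets out from ylide 4 and comes back at isocoumarin 6. The phenol is carried masked and revealed afterwards by chelation control. Commercial 2,4-dimethoxybenzoic acid F1 is annulated with 4 under the same ruthenium carboxylate catalysis to 6,8-dimethoxy-3-pentylisocoumarin F2, which is isolated. BCl3 (CH2Cl2, −78 to 0 °C) then removes only the methyl ether peri to the lactone carbonyl and gives 6. Compound 6 is opened with KOH to 7 as in the second stage of step 2.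

Step 5. The activated keto acid may close to isocoumarin 6 through its enol faster than phenol 11 attacks. The fallback sets out from 7 and comes back at 13, with the ketone masked so that no enol is available.
- Acid 7 with ethane-1,2-dithiol and BF3·OEt2 (CH2Cl2, 0 °C) gives 2-hydroxy-4-methoxy-6-[(2-pentyl-1,3-dithiolan-2-yl)methyl]benzoic acid F3. Any lactone 6 formed under the Lewis acid is funnelled to the same product.
- DCC coupling of F3 with 11 gives the dithiolane-protected depside aldehyde F4.
- MeI and CaCO3 in MeCN–H2O at 45 °C release the ketone to give 13 before the chlorite oxidation.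

Step 4. Formylation para to OMe or between the two oxygens may dominate. The fallback sets out from 8 and comes back at 11, and fixes the regiochemistry through symmetry and chelation instead of donor strength.
- BBr3 converts 8 into olivetol F5.
- Vilsmeier formylation of this symmetric resorcinol gives 2,4-dihydroxy-6-pentylbenzaldehyde F6.
- TIPSCl with imidazole silylates only the non-chelated 4-OH and gives 2-hydroxy-6-pentyl-4-(triisopropylsilyloxy)benzaldehyde F7.
- MeI with K2CO3 methylates the 2-OH and gives 2-methoxy-6-pentyl-4-(triisopropylsilyloxy)benzaldehyde F8.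
- Bu4NF buffered with AcOH (THF, 0 °C) frees the 4-OH and gives 11.

**Further compounds**
F1 | step 2 | 2,4-dimethoxybenzoic acid (purchased) | COc1ccc(C(=O)O)c(OC)c1
F2 | step 2 | 6,8-dimethoxy-3-pentyl-1H-isochromen-1-one | CCCCCC1=Cc2cc(OC)cc(OC)c2C(=O)O1
F3 | step 5 | 2-hydroxy-4-methoxy-6-[(2-pentyl-1,3-dithiolan-2-yl)methyl]benzoic acid | CCCCCC1(Cc2cc(OC)cc(O)c2C(=O)O)SCCS1
F4 | step 5 | 4-formyl-3-methoxy-5-pentylphenyl 2-hydroxy-4-methoxy-6-[(2-pentyl-1,3-dithiolan-2-yl)methyl]benzoate | CCCCCC1(Cc2cc(OC)cc(O)c2C(=O)Oc2cc(CCCCC)c(C=O)c(OC)c2)SCCS1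
F5 | step 4 | olivetol (5-pentylbenzene-1,3-diol) | CCCCCc1cc(O)cc(O)c1
F6 | step 4 | 2,4-dihydroxy-6-pentylbenzaldehyde | CCCCCc1cc(O)cc(O)c1C=O
F7 | step 4 | 2-hydroxy-6-pentyl-4-(triisopropylsilyloxy)benzaldehyde | CCCCCc1cc(O[Si](C(C)C)(C(C)C)C(C)C)cc(O)c1C=O
F8 | step 4 | 2-methoxy-6-pentyl-4-(triisopropylsilyloxy)benzaldehyde | CCCCCc1cc(O[Si](C(C)C)(C(C)C)C(C)C)cc(OC)c1C=O
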